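## Retrosynthetic overview
1. The last step is hydrogenolysis of five benzyl ethers. Before it, the central hindered benzoate C(=O)–O bond is cut into a western secondary alcohol (arylpropanol + hydroxybutyrate) and an eastern benzoic acid (resorcylate + hydroxybutyrate), which are of similar size.
2. Each half is cut at its aliphatic ester into the same (R)-1-[3,5-bis(benzyloxy)phenyl]propan-2-ol and an O-protected (R)-3-hydroxybutanoic acid (TBS in the west, Bn in the east). The eastern CO2H is added to the arene by formylation and oxidation.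
3. The arylpropanol comes from an aryl Grignard reagent and (R)-propylene oxide. The aryl bromide comes from 3-bromophenol by meta C–H borylation/oxidation.
4. No ring is formed: both benzene rings come intact from 3-bromophenol. All four (R) centres come from the chiral pool ((R)-propylene oxide twice, methyl (R)-3-hydroxybutanoate twice).

Assumption: the target is the all-(R) isomer encoded by the SMILES, and metal alkoxides or carboxylates that are only protonated at work-up are not numbered separately.

## Route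

Step 1
Reactants: 1 3-bromophenol
Product: 2 (3-bromophenoxy)(tert-butyl)dimethylsilane
Conditions: TBSCl, imidazole, DMF, rt
Reagents that add atoms: tert-butyldimethylsilyl chloride (TBSCl) CC(C)(C)[Si](C)(C)Cl
Why: Imidazole-promoted O-silylation (Corey protocol) masks the acidic phenol with a bulky group that has no arene C–H bonds of its own, which the next step needs.

Step 2
Reactants: 2 (3-bromophenoxy)(tert-butyl)dimethylsilane
Product: 4 3-bromo-5-[(tert-butyldimethylsilyl)oxy]phenol, via aryl pinacol boronate 3 (not isolated)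
Conditions: [Ir(OMe)(cod)]2 (1.5 mol %), dtbpy (3 mol %), HBpin, THF, 60 °C; evaporate; then Oxone, acetone/H2O, 0 °C → rt, 15 min
Reagents that add atoms: pinacolborane CC1(C)OBOC1(C)C (boryl group, held in 3 only); Oxone, active salt potassium peroxymonosulfate [K+].[O-]S(=O)(=O)OO (phenol oxygen)
Why: Sterically controlled Ir-catalysed C–H borylation (Hartwig–Miyaura–Smith) attacks only C5, the one C–H without an ortho neighbour, leaves C–Br intact, and ipso-oxidation of the C–B bond places the OH at that carbon.

Step 3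
Reactants: 4 3-bromo-5-[(tert-butyldimethylsilyl)oxy]phenol
Product: 5 1,3-bis(benzyloxy)-5-bromobenzene
Conditions: BnBr (2.3 equiv), KF, K2CO3, DMF, rt → 50 °C
Reagents that add atoms: benzyl bromide BrCc1ccccc1
Why: This is a Williamson ether synthesis in which carbonate ionises the free phenol and fluoride unmasks the aryl silyl ether in situ, so both oxygens (and any phenol already desilylated in step 2) converge on the same dibenzyl ether.

Step 4
Reactants: 5 1,3-bis(benzyloxy)-5-bromobenzene; 6 (R)-2-methyloxirane ((R)-propylene oxide)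
Product: 8 (R)-1-[3,5-bis(benzyloxy)phenyl]propan-2-ol, via aryl Grignard reagent 7 (not isolated)
Conditions: Mg, THF, reflux; then CuI (10 mol %), 6, THF, −30 → 0 °C; 1 M HCl quench
Reagents that add atoms: magnesium [Mg] (held in 7 only)
Why: Copper-catalysed SN2 opening of the epoxide by the Grignard reagent occurs at the unhindered CH2 terminus, so the C–O bond at the stereocentre is never broken and (R)-epoxide gives the (R)-alcohol.

Step 5
Reactants: 9 methyl (R)-3-hydroxybutanoate
Product: 10 methyl (R)-3-[(tert-butyldimethylsilyl)oxy]butanoate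
Conditions: TBSCl, imidazole, DMF, 0 °C → rt
Reagents that add atoms: tert-butyldimethylsilyl chloride (TBSCl) CC(C)(C)[Si](C)(C)Cl
Why: O-silylation leaves the purchased (R) centre untouched and installs a group that can later be removed without disturbing benzyl ethers.

Step 6
Reactants: 10 methyl (R)-3-[(tert-butyldimethylsilyl)oxy]butanoate
Product: 11 (R)-3-[(tert-butyldimethylsilyl)oxy]butanoic acid
Conditions: LiOH, THF/MeOH/H2O, 0 °C → rt; then 1 M HCl to pH 3–4, 0 °C
Reagents that add atoms: lithium hydroxide [Li+].[OH-]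
Why: Cold BAc2 saponification of the methyl ester is faster than E1cB loss of the silyloxy group, so the TBS ether and the (R) centre survive.

Step 7
Reactants: 9 methyl (R)-3-hydroxybutanoate
Product: 12 methyl (R)-3-(benzyloxy)butanoate
Conditions: BnOC(=NH)CCl3, TfOH (5 mol %), cyclohexane/CH2Cl2, 0 °C → rt
Reagents that add atoms: benzyl 2,2,2-trichloroacetimidate N=C(OCc1ccccc1)C(Cl)(Cl)Cl
Why: Acid-catalysed trichloroacetimidate O-benzylation avoids the base that would cause β-elimination or retro-aldol cleavage, and it alkylates oxygen without touching the C–O bond of the (R) centre.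

Step 8
Reactants: 12 methyl (R)-3-(benzyloxy)butanoate
Product: 13 (R)-3-(benzyloxy)butanoic acid
Conditions: LiOH, THF/H2O, 0 °C → rt; then 1 M HCl
Reagents that add atoms: lithium hydroxide [Li+].[OH-]
Why: Mild BAc2 saponification removes the methyl ester while the benzyl ether and the (R) centre stay intact.

Step 9
Reactants: 8 (R)-1-[3,5-bis(benzyloxy)phenyl]propan-2-ol; 11 (R)-3-[(tert-butyldimethylsilyl)oxy]butanoic acid
Product: 14 (R)-1-[3,5-bis(benzyloxy)phenyl]propan-2-yl (R)-3-[(tert-butyldimethylsilyl)oxy]butanoate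
Conditions: DCC, DMAP (10 mol %), CH2Cl2, 0 °C → rt
Reagents that add atoms: none
Why: Steglich esterification acylates the unhindered secondary alcohol through the acylpyridinium ion without breaking a bond at either stereocentre, so both stay (R).

Step 10
Reactants: 14 (R)-1-[3,5-bis(benzyloxy)phenyl]propan-2-yl (R)-3-[(tert-butyldimethylsilyl)oxy]butanoate
Product: 15 (R)-1-[3,5-bis(benzyloxy)phenyl]propan-2-yl (R)-3-hydroxybutanoate
Conditions: HF·pyridine, THF, 0 °C → rt
Reagents that add atoms: none
Why: Fluoride-driven desilylation in a mildly acidic medium frees the alcohol without the base-induced β-elimination that TBAF could cause, and the ester and benzyl ethers are inert to it.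

Step 11
Reactants: 8 (R)-1-[3,5-bis(benzyloxy)phenyl]propan-2-ol; 13 (R)-3-(benzyloxy)butanoic acid
Product: 16 (R)-1-[3,5-bis(benzyloxy)phenyl]propan-2-yl (R)-3-(benzyloxy)butanoate
Conditions: DCC, DMAP (10 mol %), CH2Cl2, 0 °C → rt
Reagents that add atoms: none
Why: Steglich esterification works as in step 9, with retention at both (R) centres, and it also masks the side-chain OH before the electrophilic step that follows.

Step 12
Reactants: 16 (R)-1-[3,5-bis(benzyloxy)phenyl]propan-2-yl (R)-3-(benzyloxy)butanoate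
Product: 18 (R)-1-[3,5-bis(benzyloxy)-2-formylphenyl]propan-2-yl (R)-3-(benzyloxy)butanoate, via aryl iminium salt 17 (not isolated)
Conditions: POCl3, DMF, 0 °C → rt; then aq NaOAc, 0 °C → rt
Reagents that add atoms: N,N-dimethylformamide CN(C)C=O (formyl carbon); water O (aldehyde oxygen); phosphoryl chloride O=P(Cl)(Cl)Cl (counter-ion of 17 only)
Why: Vilsmeier–Haack formylation goes to the ring position ortho to one OBn and para to the other (the two such sites are equivalent by symmetry), as in 3,5-dialkoxytoluenes, and esters and benzyl ethers tolerate the reagent.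

Step 13
Reactants: 18 (R)-1-[3,5-bis(benzyloxy)-2-formylphenyl]propan-2-yl (R)-3-(benzyloxy)butanoate
Product: 19 2,4-bis(benzyloxy)-6-[(R)-2-{[(R)-3-(benzyloxy)butanoyl]oxy}propyl]benzoic acid
Conditions: NaClO2, NaH2PO4, 2-methyl-2-butene (excess), t-BuOH/THF/H2O, 0 °C → rt
Reagents that add atoms: sodium chlorite [Na+].[O-]Cl=O
Why: Pinnick (Lindgren–Kraus) oxidation converts the aldehyde selectively to the acid at buffered pH, and the alkene scavenges HOCl before it can chlorinate the electron-rich ring.

Step 14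
Reactants: 19 2,4-bis(benzyloxy)-6-[(R)-2-{[(R)-3-(benzyloxy)butanoyl]oxy}propyl]benzoic acid; 15 (R)-1-[3,5-bis(benzyloxy)phenyl]propan-2-yl (R)-3-hydroxybutanoate
Product: 21 penta-O-benzyl hansforester J, via acid chloride 20 (not isolated)
Conditions: (COCl)2, DMF (cat.), CH2Cl2, 0 °C → rt, evaporate; then 15, Et3N, DMAP (30 mol %), CH2Cl2, 0 °C → rt
Reagents that add atoms: oxalyl chloride O=C(Cl)C(=O)Cl (chlorine held in 20 only, no atom reaches 21)
Why: The electron-rich 2,6-disubstituted acid is activated as its acid chloride and transferred by DMAP nucleophilic catalysis to the secondary alcohol, whose C–O bond is kept, so the inner hydroxybutyrate centre stays (R).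

Step 15
Reactants: 21 penta-O-benzyl hansforester J
Product: 22 hansforester J
Conditions: H2 (1 atm), 10 % Pd/C, EtOAc/THF, rt
Reagents that add atoms: none
Why: Neutral catalytic hydrogenolysis removes the four aryl benzyl ethers and the one alkyl benzyl ether, while the four esters, whose alkyl C–O bonds are homobenzylic and not benzylic, and the four (R) centres are untouched.

## Compound list
1 | 3-bromophenol | Oc1cccc(Br)c1 | starting material
2 | (3-bromophenoxy)(tert-butyl)dimethylsilane | CC(C)(C)[Si](C)(C)Oc1cccc(Br)c1 | intermediate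
3 | 2-{3-bromo-5-[(tert-butyldimethylsilyl)oxy]phenyl}-4,4,5,5-tetramethyl-1,3,2-dioxaborolane | CC(C)(C)[Si](C)(C)Oc1cc(Br)cc(B2OC(C)(C)C(C)(C)O2)c1 | intermediate
4 | 3-bromo-5-[(tert-butyldimethylsilyl)oxy]phenol | CC(C)(C)[Si](C)(C)Oc1cc(O)cc(Br)c1 | intermediate
5 | 1,3-bis(benzyloxy)-5-bromobenzene | Brc1cc(OCc2ccccc2)cc(OCc2ccccc2)c1 | intermediate
6 | (R)-2-methyloxirane | C[C@@H]1CO1 | starting material
7 | [3,5-bis(benzyloxy)phenyl]magnesium bromide | Br[Mg]c1cc(OCc2ccccc2)cc(OCc2ccccc2)c1 | intermediate
8 | (R)-1-[3,5-bis(benzyloxy)phenyl]propan-2-ol | C[C@H](Cc1cc(OCc2ccccc2)cc(OCc2ccccc2)c1)O | intermediate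
9 | methyl (R)-3-hydroxybutanoate | COC(=O)C[C@@H](C)O | starting material
10 | methyl (R)-3-[(tert-butyldimethylsilyl)oxy]butanoate | COC(=O)C[C@@H](C)O[Si](C)(C)C(C)(C)C | intermediate
11 | (R)-3-[(tert-butyldimethylsilyl)oxy]butanoic acid | OC(=O)C[C@@H](C)O[Si](C)(C)C(C)(C)C | intermediate
12 | methyl (R)-3-(benzyloxy)butanoate | COC(=O)C[C@@H](C)OCc1ccccc1 | intermediate
13 | (R)-3-(benzyloxy)butanoic acid | OC(=O)C[C@@H](C)OCc1ccccc1 | intermediate
14 | (R)-1-[3,5-bis(benzyloxy)phenyl]propan-2-yl (R)-3-[(tert-butyldimethylsilyl)oxy]butanoate | C[C@H](Cc1cc(OCc2ccccc2)cc(OCc2ccccc2)c1)OC(=O)C[C@@H](C)O[Si](C)(C)C(C)(C)C | intermediate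
15 | (R)-1-[3,5-bis(benzyloxy)phenyl]propan-2-yl (R)-3-hydroxybutanoate | C[C@H](Cc1cc(OCc2ccccc2)cc(OCc2ccccc2)c1)OC(=O)C[C@@H](C)O | intermediate
16 | (R)-1-[3,5-bis(benzyloxy)phenyl]propan-2-yl (R)-3-(benzyloxy)butanoate | C[C@H](Cc1cc(OCc2ccccc2)cc(OCc2ccccc2)c1)OC(=O)C[C@@H](C)OCc1ccccc1 | intermediate
17 | N-{2,4-bis(benzyloxy)-6-[(R)-2-{[(R)-3-(benzyloxy)butanoyl]oxy}propyl]benzylidene}-N-methylmethanaminium dichlorophosphate | C[N+](C)=Cc1c(OCc2ccccc2)cc(OCc2ccccc2)cc1C[C@@H](C)OC(=O)C[C@@H](C)OCc1ccccc1.[O-]P(=O)(Cl)Cl | intermediate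
18 | (R)-1-[3,5-bis(benzyloxy)-2-formylphenyl]propan-2-yl (R)-3-(benzyloxy)butanoate | O=Cc1c(OCc2ccccc2)cc(OCc2ccccc2)cc1C[C@@H](C)OC(=O)C[C@@H](C)OCc1ccccc1 | intermediate
19 | 2,4-bis(benzyloxy)-6-[(R)-2-{[(R)-3-(benzyloxy)butanoyl]oxy}propyl]benzoic acid | OC(=O)c1c(OCc2ccccc2)cc(OCc2ccccc2)cc1C[C@@H](C)OC(=O)C[C@@H](C)OCc1ccccc1 | intermediate
20 | 2,4-bis(benzyloxy)-6-[(R)-2-{[(R)-3-(benzyloxy)butanoyl]oxy}propyl]benzoyl chloride | ClC(=O)c1c(OCc2ccccc2)cc(OCc2ccccc2)cc1C[C@@H](C)OC(=O)C[C@@H](C)OCc1ccccc1 | intermediate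
21 | penta-O-benzyl hansforester J (all four phenols and the terminal alcohol as benzyl ethers, all-(R)) | C[C@H](Cc1cc(OCc2ccccc2)cc(OCc2ccccc2)c1)OC(=O)C[C@@H](C)OC(=O)c1c(OCc2ccccc2)cc(OCc2ccccc2)cc1C[C@@H](C)OC(=O)C[C@@H](C)OCc1ccccc1 | intermediate
22 | hansforester J | C[C@H](Cc1cc(O)cc(O)c1)OC(=O)C[C@@H](C)OC(=O)c1c(O)cc(O)cc1C[C@@H](C)OC(=O)C[C@@H](C)O | target

## Step count and weak points
Total step count: 15.
Longest linear sequence: 9 steps (1 → 2 → 3 → 4 → 11 → 12 → 13 → 14 → 15).

**Step 14 (fragment union).** The acyl carbon is flanked by two ortho substituents and the nucleophile is a secondary β-hydroxy ester. Acylation may therefore be slow, and the β-aroyloxy ester product can undergo E1cB elimination to the crotonate.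

The fallback sets out from 15, with 19 unchanged as partner, and comes back at 21. It activates the alcohol instead of the acid.
- Compound 15 is oxidised with Dess–Martin periodinane (CH2Cl2, rt) to (R)-1-[3,5-bis(benzyloxy)phenyl]propan-2-yl 3-oxobutanoate F1.
- Noyori hydrogenation (RuCl2[(S)-BINAP], H2 50 bar, EtOH/CH2Cl2, 50 °C) then gives, under catalyst control, the epimeric (R)-1-[3,5-bis(benzyloxy)phenyl]propan-2-yl (S)-3-hydroxybutanoate F2.
- Mitsunobu esterification with acid 19 (PPh3, DIAD, toluene, 0 °C → rt) follows. The carboxylate oxygen is now the nucleophile, so hindrance at the acyl carbon no longer matters. SN2 inversion turns the (S) carbinol into the required (R) ester 21.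

**Step 12 (formylation).** Possible failures are attack between the two OBn groups, loss of the ortho benzyl ether, and sluggish reaction next to the branched side chain.

The fallback sets out from 16 and comes back at 19, so steps 12 and 13 are both bypassed.
- Iodination with NIS (cat. TFA, MeCN, 0 °C) occurs para to one OBn group and gives (R)-1-[3,5-bis(benzyloxy)-2-iodophenyl]propan-2-yl (R)-3-(benzyloxy)butanoate F3.
- Palladium-catalysed hydroxycarbonylation (Pd(OAc)2, Xantphos, CO 1 atm, Et3N, DMF/H2O, 70 °C) converts the C–I bond directly into the carboxylic acid 19.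

**Step 4 (epoxide opening).** Both aromatic units depend on this step. Grignard initiation, Wurtz coupling and halohydrin formation from the epoxide could all reduce the yield.

The fallback sets out from 5 and comes back at 8. It sets the stereocentre by reduction instead of taking it from the chiral pool.
- Palladium-catalysed mono-α-arylation of acetone ([Pd(cinnamyl)Cl]2, Mor-DalPhos, Cs2CO3, acetone, 90 °C) gives 1-[3,5-bis(benzyloxy)phenyl]propan-2-one F4.
- An (R)-selective, anti-Prelog alcohol dehydrogenase (Lactobacillus kefir type, NADP+, i-PrOH, pH 7 buffer, 30 °C) reduces F4 to the (R)-alcohol 8.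

## Further compounds
F1 | step 14 | (R)-1-[3,5-bis(benzyloxy)phenyl]propan-2-yl 3-oxobutanoate | C[C@H](Cc1cc(OCc2ccccc2)cc(OCc2ccccc2)c1)OC(=O)CC(C)=O
F2 | step 14 | (R)-1-[3,5-bis(benzyloxy)phenyl]propan-2-yl (S)-3-hydroxybutanoate | C[C@H](Cc1cc(OCc2ccccc2)cc(OCc2ccccc2)c1)OC(=O)C[C@H](C)O
F3 | step 12 | (R)-1-[3,5-bis(benzyloxy)-2-iodophenyl]propan-2-yl (R)-3-(benzyloxy)butanoate | Ic1c(OCc2ccccc2)cc(OCc2ccccc2)cc1C[C@@H](C)OC(=O)C[C@@H](C)OCc1ccccc1
F4 | step 4 | 1-[3,5-bis(benzyloxy)phenyl]propan-2-one | CC(=O)Cc1cc(OCc2ccccc2)cc(OCc2ccccc2)c1
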